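## Structural features

The target is a linear heptameric phlorotannin: seven benzene rings, lettered A to G with the atoms of each ring numbered 1 to 6 in the order of the target SMILES, are joined head to tail by six diaryl ether oxygens and carry eighteen free phenolic hydroxyls; there is no stereocentre, so no stereocentres stand next to each other. Ring A is a 2,4,6-trihydroxyphenyl group whose carbon 4 is bound through oxygen to B1, and ring G is a 3,4,5-trihydroxyphenyl group bound through the oxygen on G1 to carbon 4 of ring F. Rings B and F are 1,4-diether rings in which the oxygen on carbon 4 is flanked by two hydroxyls, rings C and E are pentaoxygenated with their two ether oxygens ortho to each other (C1/C6, E1/E6), and ring D is tetraoxygenated with ethers at D1 and D5 and hydroxyls at D3 and D4. The free polyphenol, with its pyrogallol and hydroxyhydroquinone units, is very easily oxidised, so the oxygens must stay masked until the last operation. The per-O-methyl intermediates are themselves electron-rich arenes (ring A has two CH positions, each flanked by two methoxy groups) and do not tolerate strong electrophiles or oxidants. The real difficulty is making diaryl ether bonds at oxygens that are flanked on both sides (B4, C6, E6 and carbon 4 of ring F) on rings without electron-withdrawing groups, and above all joining two trimer-sized halves at ring D, where neither D1 nor D5 is activated for substitution. The key step uses the pattern of ring D: D4 is a phenol carbon between oxygenated D3 and D5, D1 carries the ring C oxygen, and D2 and D6 are CH. This is the pattern obtained when a 1,3-dioxygenated acetone (D3–D4–D5) condenses with a 2-aryloxymalonaldehyde equivalent (D2–D1–D6), so ring D can be built between the two halves and need not be substituted.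

## Logic of the disconnections

30 to 29. The seventeen O–CH3 bonds are cut. 30 is too air-sensitive and too polar to carry through a synthesis, whereas methyl ethers survive every basic, oxidative and copper-mediated step. The gain is that every earlier intermediate is a stable, soluble compound. The demand is one exhaustive ether cleavage that reaches all methoxy groups, leaves the six diaryl ether bonds intact and is run with exclusion of air.

29 to 14 and 26. Bonds D2–D3 and D5–D6 are cut, so ring D falls into a three-carbon unit D2–D1–D6 on the C6 oxygen and a three-carbon unit D3–D4–D5 on the E1 oxygen. The cut is made here because D1 and D5 cannot be activated for substitution and the C6 oxygen is flanked on both sides. The gain is full convergence into two halves of similar size, with all four ring D oxygens already in place. The demand is that cross-condensation beats self-condensation of 26 and that the base is strong enough for two α-deprotonations.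

14 to 13, 12, and 10 with 11. The bond between the D1 carbon and one aminomethylene carbon is cut, then the aldehyde is masked as its acetal, then the O–CH2 bond is cut. Aminomethylenation of an aldehyde methylene under neutral conditions is chosen because electrophilic formylating agents would attack ring A. The gain is that the whole three-carbon unit hangs on one phenol oxygen. The demand is an alkylation that works on a doubly flanked phenol and gentle handling of the sensitive 13.

26 to 25, then 23 with 24. The ketone is taken back to the secondary alcohol, and the E1 oxygen–CH2 bond is then cut as an epoxide opening. The D3 methoxy group arrives with 24, which makes this one step shorter than a halohydrin, epoxide and methanolysis relay. The demand is attack at the unsubstituted epoxide carbon and an oxidation mild enough for the methoxyarenes.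

10 to 8 (through 9), then 5 with 7, and 7 to 6. The C6 hydroxyl is traced to a formyl group (aryl C–C to aryl C–O), and the C1–O–B4 ether bond is then cut. The formyl group serves twice: it activates the ortho C–Br bond for coupling and it is the latent phenol. 7 comes from 6 by formylation at one of its two equivalent free positions. The demand is a coupling that accepts the doubly flanked phenol 5.

5 to 3 (through 4), then 1 with 2. The same pair of operations unmasks B4–OH and cuts the ether bond between carbon 4 of ring A and B1. The bromide of 2 is para to the formyl group and unhindered, so the hindered partner is the phenol only. The gain is two catalogue compounds.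

23 to 21 (through 22), then 19 with 20. The E1 hydroxyl is traced to a formyl group and the ether bond between E6 and carbon 1 of ring F is cut. The ortho formyl group of 20 must compensate for a C–Br bond flanked on both sides, while the phenol 19 is unhindered.

19 to 17 (through 18), then 15 with 16. The hydroxyl on carbon 1 of ring F is traced to a formyl group and the ether bond between carbon 4 of ring F and G1 is cut. The phenol 15 is unhindered and electron-rich, but the bromide of 16 lies between two methoxy groups, so this coupling is the most demanding of the four.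

## Other disconnections considered

Alternative 1: The two ether bonds at D1 and D5 are cut, with the oxygens staying on rings C and E, and ring D is bought as 2,4,6-trifluorobenzaldehyde A1.
- Forward key step: a one-pot double nucleophilic aromatic substitution, first the phenoxide of 10 at the para fluorine and then the phenoxide of 23 at an ortho fluorine. This would give the heptamer A2, whose ring D is a 2-fluoro-4,6-bis(aryloxy)benzaldehyde. Methoxy-defluorination to A3 and Dakin oxidation would then give 29.
- In its favour: it uses the same phenols 10 and 23 and needs none of the five steps that attach the three-carbon units (steps 6, 7, 8, 13 and 14). It is three steps from the phenols to 29 against six, so on step economy it is the better plan. It also avoids a ring construction.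
- Against it: three successive substitutions are needed on a ring that becomes less electrophilic with each aryloxy or methoxy group. The first site selection (para against two ortho fluorines) rests on kinetics alone, with the most hindered nucleophile of the route. Ortho attack or double substitution would give regioisomeric heptamers that would be very hard to separate or tell apart.
- Comparison: on structure both plans give the same 29. On mechanism the chosen plan is safer, since the constitution of 14 and 26 fixes the pattern of ring D and no site selectivity is involved. On step economy Alternative 1 wins.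

Alternative 2: Bond E1–E2 is cut inside ring E, which would then be assembled on the phenol oxygen of 19 from a four-carbon squarate unit and a two-carbon methoxyvinyl unit.
- Forward key step: 19 would be joined to dimethyl squarate A4, a metallated methyl vinyl ether added to the carbonyl remote from the aryloxy carbon, and the tertiary alkoxide methylated to give cyclobutenone A5. Thermolysis would open A5 to a vinylketene (conrotatory 4π opening with the methoxy group turning outward), and 6π closure with tautomerisation would give the phenol A6, which is identical with 23.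
- In its favour: every oxygen of the pentaoxygenated ring is placed by construction. It avoids the copper-mediated coupling at the doubly flanked bromide of 20 and the following Dakin oxidation, and on that point it is the better plan. The key step is thermal and neutral.
- Against it: it solves only ring E and leaves the joining at ring D untouched. It replaces two steps from a catalogue aldehyde with about four, including cryogenic organometallic chemistry on a mixed aryl methyl squarate that can lose aryloxide by addition–elimination.
- Comparison: on structure it is the equal of the chosen sub-route, since both are regiochemically unambiguous. On mechanism it is the better at the hindered C–O bond. On step economy it is worse.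

Alternative 3: The ring A bond between the ether-bearing carbon 4 and the neighbouring carbon 3 is cut, so ring A would be folded from a triketide chain hanging on the B1 oxygen of the hexamer phenol A7.
- Forward key step: the S-tert-butyl 6-aryloxy-3,5-dioxohexanethioate A8 would be treated with a lithium amide base. The aryloxy-bearing carbon 6 would attack the thioester carbonyl in a Claisen (Dieckmann-type) closure, thiolate would be lost and enolisation would give the phloroglucinol ring of A9.
- In its favour: it follows the biosynthetic logic of phloroglucinols, and ring A arrives unprotected, so the last step would cleave fifteen methyl ethers and not seventeen. On that point it is the better plan.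
- Against it: ring A is terminal, so the closure joins nothing. A7 already contains ring D and must itself be made by one of the other plans. The chain needs at least three steps to install, where the chosen route takes ring A from catalogue compound 1. Closure through oxygen to a 4-hydroxypyran-2-one, the usual fate of 3,5-dioxo esters, would compete with the carbon closure.
- Comparison: on structure it gives a closely related late intermediate. On mechanism it carries a chemoselectivity question that the chosen plan does not have. On step economy it is clearly worse.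

Key step: step 15

Assumption: 24 is used as the racemate because its stereocentre becomes the carbonyl carbon of 26; 2, 6, 16 and 20 are taken as catalogue compounds; the C=C geometry of 14 is drawn Z but is immaterial, since this push-pull alkene isomerises freely.

## Route

Step 1
Reactants: 1 2,4,6-trimethoxyphenol; 2 4-bromo-2,6-dimethoxybenzaldehyde
Product: 3 2,6-dimethoxy-4-(2,4,6-trimethoxyphenoxy)benzaldehyde
Conditions: CuI (10 mol%), picolinic acid (20 mol%), K3PO4, DMSO, 90 °C, argon
Reagents that add atoms: none
Why: Ullmann-type copper-catalysed C–O coupling; the bromide of 2 is para to the formyl group and has no ortho substituent, so oxidative addition should be easy, and the CuI/picolinic acid system is suited to phenoxides with two ortho substituents such as that of 1; argon keeps the electron-rich phenoxide from oxidising.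

Step 2
Reactants: 3 2,6-dimethoxy-4-(2,4,6-trimethoxyphenoxy)benzaldehyde
Product: 5 2,6-dimethoxy-4-(2,4,6-trimethoxyphenoxy)phenol, via aryl formate 4 (not isolated)
Conditions: mCPBA, CH2Cl2, 0 °C to rt; aqueous NaHCO3/Na2S2O3 wash; then Et3N (cat.), degassed MeOH, rt
Reagents that add atoms: 3-chloroperoxybenzoic acid (mCPBA), OOC(=O)c1cccc(Cl)c1
Why: Dakin-type Baeyer–Villiger oxidation; the aryl group, made electron-rich by two ortho methoxy groups and the para aryloxy group, should migrate in preference to hydrogen to give 4, which is methanolysed only after the peracid has been removed, so that the oxidisable hydroquinone monoether 5 never meets the oxidant.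

Step 3
Reactants: 6 5-bromo-1,2,3-trimethoxybenzene
Product: 7 6-bromo-2,3,4-trimethoxybenzaldehyde
Conditions: Cl2CHOMe, TiCl4, CH2Cl2, −10 to 0 °C; then ice-water
Reagents that add atoms: dichloromethyl methyl ether, COC(Cl)Cl; water, O
Why: Rieche formylation (electrophilic aromatic substitution); 6 has only two free positions and they are equivalent, each ortho and para to methoxy groups, so a single aldehyde can form, with bromine ortho to the new formyl group.

Step 4
Reactants: 5 2,6-dimethoxy-4-(2,4,6-trimethoxyphenoxy)phenol; 7 6-bromo-2,3,4-trimethoxybenzaldehyde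
Product: 8 6-[2,6-dimethoxy-4-(2,4,6-trimethoxyphenoxy)phenoxy]-2,3,4-trimethoxybenzaldehyde
Conditions: CuI (20 mol%), picolinic acid (40 mol%), K3PO4, DMSO, 100 °C, argon
Reagents that add atoms: none
Why: Ullmann-type C–O coupling; the C–Br bond of 7 is activated by the ortho formyl group and keeps one free ortho position, which should compensate for the doubly flanked phenoxide of 5.

Step 5
Reactants: 8 6-[2,6-dimethoxy-4-(2,4,6-trimethoxyphenoxy)phenoxy]-2,3,4-trimethoxybenzaldehyde
Product: 10 6-[2,6-dimethoxy-4-(2,4,6-trimethoxyphenoxy)phenoxy]-2,3,4-trimethoxyphenol, via aryl formate 9 (not isolated)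
Conditions: mCPBA, CH2Cl2, 0 °C to rt; aqueous NaHCO3/Na2S2O3 wash; then Et3N (cat.), degassed MeOH, rt
Reagents that add atoms: 3-chloroperoxybenzoic acid (mCPBA), OOC(=O)c1cccc(Cl)c1
Why: Dakin-type Baeyer–Villiger oxidation; ortho methoxy, ortho aryloxy and para methoxy groups strongly favour aryl migration, and at 0 °C the aldehyde should be oxidised much faster than the methoxyarene rings.

Step 6
Reactants: 10 6-[2,6-dimethoxy-4-(2,4,6-trimethoxyphenoxy)phenoxy]-2,3,4-trimethoxyphenol; 11 bromoacetaldehyde diethyl acetal
Product: 12 2-{6-[2,6-dimethoxy-4-(2,4,6-trimethoxyphenoxy)phenoxy]-2,3,4-trimethoxyphenoxy}acetaldehyde diethyl acetal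
Conditions: Cs2CO3, KI (cat.), DMF, 110 °C, argon
Reagents that add atoms: none
Why: Williamson ether synthesis (SN2); Cs2CO3 in DMF gives a loosely paired phenoxide and iodide exchange raises the reactivity of the primary halide, which is needed because the phenoxide of 10 is flanked by a methoxy and an aryloxy group.

Step 7
Reactants: 12 2-{6-[2,6-dimethoxy-4-(2,4,6-trimethoxyphenoxy)phenoxy]-2,3,4-trimethoxyphenoxy}acetaldehyde diethyl acetal
Product: 13 2-{6-[2,6-dimethoxy-4-(2,4,6-trimethoxyphenoxy)phenoxy]-2,3,4-trimethoxyphenoxy}acetaldehyde
Conditions: 1 M HCl, THF, 50 °C; used crude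
Reagents that add atoms: water, O
Why: Acid-catalysed acetal hydrolysis; aryl methyl and diaryl ethers are inert to dilute aqueous acid, and the benzofuran cyclisation typical of aryloxyacetaldehyde acetals is excluded because both ortho positions of ring C are substituted.

Step 8
Reactants: 13 2-{6-[2,6-dimethoxy-4-(2,4,6-trimethoxyphenoxy)phenoxy]-2,3,4-trimethoxyphenoxy}acetaldehyde
Product: 14 (Z)-3-(dimethylamino)-2-{6-[2,6-dimethoxy-4-(2,4,6-trimethoxyphenoxy)phenoxy]-2,3,4-trimethoxyphenoxy}prop-2-enal
Conditions: tBuOCH(NMe2)2, toluene, 60 °C
Reagents that add atoms: tert-butoxybis(dimethylamino)methane (Bredereck's reagent), CC(C)(C)OC(N(C)C)N(C)C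
Why: Aminomethylenation of the α-methylene of an aldehyde with Bredereck's reagent (condensation with loss of tert-butanol and dimethylamine); unlike Vilsmeier-type reagents it does not attack arenes, so ring A is safe, and the push-pull alkene should settle in the Z form with the formyl group anti to nitrogen.

Step 9
Reactants: 15 3,4,5-trimethoxyphenol; 16 4-bromo-3,5-dimethoxybenzaldehyde
Product: 17 3,5-dimethoxy-4-(3,4,5-trimethoxyphenoxy)benzaldehyde
Conditions: CuI (20 mol%), picolinic acid (40 mol%), K3PO4, DMSO, 110 °C, argon
Reagents that add atoms: none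
Why: Ullmann-type C–O coupling; the para formyl group activates the C–Br bond of 16 and the unhindered, electron-rich phenoxide of 15 is a good partner, which should offset the two methoxy groups that flank the bromide.

Step 10
Reactants: 17 3,5-dimethoxy-4-(3,4,5-trimethoxyphenoxy)benzaldehyde
Product: 19 3,5-dimethoxy-4-(3,4,5-trimethoxyphenoxy)phenol, via aryl formate 18 (not isolated)
Conditions: mCPBA, CH2Cl2, 0 °C to rt; aqueous NaHCO3/Na2S2O3 wash; then Et3N (cat.), degassed MeOH, rt
Reagents that add atoms: 3-chloroperoxybenzoic acid (mCPBA), OOC(=O)c1cccc(Cl)c1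
Why: Dakin-type Baeyer–Villiger oxidation; 17 is the electronic analogue of 3,4,5-trimethoxybenzaldehyde, a standard substrate for this conversion, so migration of the para-oxygenated aryl group should prevail.

Step 11
Reactants: 19 3,5-dimethoxy-4-(3,4,5-trimethoxyphenoxy)phenol; 20 2-bromo-3,4,5-trimethoxybenzaldehyde
Product: 21 2-[3,5-dimethoxy-4-(3,4,5-trimethoxyphenoxy)phenoxy]-3,4,5-trimethoxybenzaldehyde
Conditions: CuI (20 mol%), picolinic acid (40 mol%), K3PO4, DMSO, 100 °C, argon
Reagents that add atoms: none
Why: Ullmann-type C–O coupling; the ortho formyl group of 20 assists oxidative addition at the flanked C–Br bond, the classical reactivity of ortho-halo aryl carbonyl compounds, and the phenoxide of 19 has two free ortho positions.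

Step 12
Reactants: 21 2-[3,5-dimethoxy-4-(3,4,5-trimethoxyphenoxy)phenoxy]-3,4,5-trimethoxybenzaldehyde
Product: 23 2-[3,5-dimethoxy-4-(3,4,5-trimethoxyphenoxy)phenoxy]-3,4,5-trimethoxyphenol, via aryl formate 22 (not isolated)
Conditions: mCPBA, CH2Cl2, 0 °C to rt; aqueous NaHCO3/Na2S2O3 wash; then Et3N (cat.), degassed MeOH, rt
Reagents that add atoms: 3-chloroperoxybenzoic acid (mCPBA), OOC(=O)c1cccc(Cl)c1
Why: Dakin-type Baeyer–Villiger oxidation; the ortho aryloxy and para methoxy groups direct aryl migration, and the phenol is set free only after the oxidant has been removed.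

Step 13
Reactants: 23 2-[3,5-dimethoxy-4-(3,4,5-trimethoxyphenoxy)phenoxy]-3,4,5-trimethoxyphenol; 24 rac-methyl glycidyl ether
Product: 25 rac-1-{2-[3,5-dimethoxy-4-(3,4,5-trimethoxyphenoxy)phenoxy]-3,4,5-trimethoxyphenoxy}-3-methoxypropan-2-ol
Conditions: K2CO3 (cat.), DMF, 90 °C
Reagents that add atoms: none
Why: Base-catalysed epoxide opening by phenoxide at the unsubstituted carbon (SN2); the secondary carbinol is formed as a racemate, which is acceptable because it is oxidised in step 14.

Step 14
Reactants: 25 rac-1-{2-[3,5-dimethoxy-4-(3,4,5-trimethoxyphenoxy)phenoxy]-3,4,5-trimethoxyphenoxy}-3-methoxypropan-2-ol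
Product: 26 1-{2-[3,5-dimethoxy-4-(3,4,5-trimethoxyphenoxy)phenoxy]-3,4,5-trimethoxyphenoxy}-3-methoxypropan-2-one
Conditions: Dess–Martin periodinane, CH2Cl2, rt
Reagents that add atoms: none
Why: Dess–Martin oxidation of a secondary alcohol under nearly neutral conditions, which should leave the methoxyarene rings untouched and avoid enolisation or aldol chemistry of the α,α'-dioxygenated ketone.

Step 15
Reactants: 14 (Z)-3-(dimethylamino)-2-{6-[2,6-dimethoxy-4-(2,4,6-trimethoxyphenoxy)phenoxy]-2,3,4-trimethoxyphenoxy}prop-2-enal; 26 1-{2-[3,5-dimethoxy-4-(3,4,5-trimethoxyphenoxy)phenoxy]-3,4,5-trimethoxyphenoxy}-3-methoxypropan-2-one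
Product: 29 heptadeca-O-methyl heptamer D4-phenol, via aminodienone 27 (not isolated), via cyclised amine adduct 28 (not isolated)
Conditions: KOtBu (3 equiv), THF/tBuOH, argon; 26 (1.2 equiv) added slowly to 14 and base at 0 °C, then 60 °C; AcOH quench
Reagents that add atoms: none
Why: This is a [3+3] phenol benzannulation, and the closest known reaction type is the base-mediated union of a ketone of the CH2–CO–CH2 type with a 2-substituted three-carbon 1,3-dielectrophile (a vinamidinium salt, a 3-aminoacrolein or nitromalonaldehyde), which delivers a para-substituted phenol. KOtBu deprotonates 26, whose α-hydrogens are acidified by the adjacent oxygens, and the enolate condenses with the formyl carbon of 14 (aldol addition, then loss of water) to give 27, which sets the first new ring bond (drawn as D5–D6). Deprotonation at the second α-methylene gives a dienolate that is a 1-oxido-hexatriene, and ring D closes by thermal disrotatory 6π electrocyclisation (formally a 6-endo-trig attack of the α-carbon on the enamine carbon) to 28, which sets the second new ring bond (D2–D3). Vinylogous E1cB loss of dimethylamine and tautomerisation then give the phenoxide of 29, and this aromatisation makes the sequence irreversible and drains reversible side equilibria such as oxa-6π closure to a 2H-pyran. No stereocentre is present in 29, and the two sp3 centres of 28 are transient. The selectivity needed is cross-condensation ahead of self-condensation of 26, which is served by the non-enolisable 14 and by slow addition of 26, so that each enolate meets an excess of the three-carbon partner. No regiochemical question arises, since the two ends of the aminoacrolein unit finish as D2 and D6, which are both CH and interchangeable, and it therefore does not matter which α-carbon of 26 reacts first. The oxygens at D1, D3, D4 and D5 are all carried in by 14 and 26, so the step makes no carbon–oxygen bond at a crowded position.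

Step 16
Reactants: 29 heptadeca-O-methyl heptamer D4-phenol
Product: 30 target octadecaphenol CNP0130704.0
Conditions: BBr3 (excess, 1 M in CH2Cl2), CH2Cl2, −78 °C to rt, argon; then MeOH, water; Sephadex LH-20, degassed MeOH
Reagents that add atoms: none
Why: Lewis acid ether cleavage; BBr3 coordinates each methoxy oxygen and bromide attacks the methyl carbon (SN2), whereas the six diaryl ether bonds offer no sp3 carbon and should stay intact; exclusion of air and an acidic work-up protect the polyphenol.

## Compound list

1 | 2,4,6-trimethoxyphenol | COc1cc(OC)c(O)c(OC)c1 | starting material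
2 | 4-bromo-2,6-dimethoxybenzaldehyde | COc1cc(Br)cc(OC)c1C=O | starting material
3 | 2,6-dimethoxy-4-(2,4,6-trimethoxyphenoxy)benzaldehyde | O=Cc1c(OC)cc(Oc2c(OC)cc(OC)cc2OC)cc1OC | intermediate
4 | 2,6-dimethoxy-4-(2,4,6-trimethoxyphenoxy)phenyl formate (not isolated) | O=COc1c(OC)cc(Oc2c(OC)cc(OC)cc2OC)cc1OC | intermediate
5 | 2,6-dimethoxy-4-(2,4,6-trimethoxyphenoxy)phenol | Oc1c(OC)cc(Oc2c(OC)cc(OC)cc2OC)cc1OC | intermediate
6 | 5-bromo-1,2,3-trimethoxybenzene | COc1cc(Br)cc(OC)c1OC | starting material
7 | 6-bromo-2,3,4-trimethoxybenzaldehyde | O=Cc1c(Br)cc(OC)c(OC)c1OC | intermediate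
8 | 6-[2,6-dimethoxy-4-(2,4,6-trimethoxyphenoxy)phenoxy]-2,3,4-trimethoxybenzaldehyde | O=Cc1c(OC)c(OC)c(OC)cc1Oc1c(OC)cc(Oc2c(OC)cc(OC)cc2OC)cc1OC | intermediate
9 | 6-[2,6-dimethoxy-4-(2,4,6-trimethoxyphenoxy)phenoxy]-2,3,4-trimethoxyphenyl formate (not isolated) | O=COc1c(OC)c(OC)c(OC)cc1Oc1c(OC)cc(Oc2c(OC)cc(OC)cc2OC)cc1OC | intermediate
10 | 6-[2,6-dimethoxy-4-(2,4,6-trimethoxyphenoxy)phenoxy]-2,3,4-trimethoxyphenol (per-O-methyl ABC phenol) | Oc1c(OC)c(OC)c(OC)cc1Oc1c(OC)cc(Oc2c(OC)cc(OC)cc2OC)cc1OC | intermediate
11 | bromoacetaldehyde diethyl acetal | CCOC(CBr)OCC | starting material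
12 | 2-{6-[2,6-dimethoxy-4-(2,4,6-trimethoxyphenoxy)phenoxy]-2,3,4-trimethoxyphenoxy}acetaldehyde diethyl acetal | CCOC(COc1c(OC)c(OC)c(OC)cc1Oc1c(OC)cc(Oc2c(OC)cc(OC)cc2OC)cc1OC)OCC | intermediate
13 | 2-{6-[2,6-dimethoxy-4-(2,4,6-trimethoxyphenoxy)phenoxy]-2,3,4-trimethoxyphenoxy}acetaldehyde | O=CCOc1c(OC)c(OC)c(OC)cc1Oc1c(OC)cc(Oc2c(OC)cc(OC)cc2OC)cc1OC | intermediate
14 | (Z)-3-(dimethylamino)-2-{6-[2,6-dimethoxy-4-(2,4,6-trimethoxyphenoxy)phenoxy]-2,3,4-trimethoxyphenoxy}prop-2-enal | O=C/C(=C/N(C)C)Oc1c(OC)c(OC)c(OC)cc1Oc1c(OC)cc(Oc2c(OC)cc(OC)cc2OC)cc1OC | intermediate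
15 | 3,4,5-trimethoxyphenol | COc1cc(O)cc(OC)c1OC | starting material
16 | 4-bromo-3,5-dimethoxybenzaldehyde | COc1cc(C=O)cc(OC)c1Br | starting material
17 | 3,5-dimethoxy-4-(3,4,5-trimethoxyphenoxy)benzaldehyde | O=Cc1cc(OC)c(Oc2cc(OC)c(OC)c(OC)c2)c(OC)c1 | intermediate
18 | 3,5-dimethoxy-4-(3,4,5-trimethoxyphenoxy)phenyl formate (not isolated) | O=COc1cc(OC)c(Oc2cc(OC)c(OC)c(OC)c2)c(OC)c1 | intermediate
19 | 3,5-dimethoxy-4-(3,4,5-trimethoxyphenoxy)phenol | Oc1cc(OC)c(Oc2cc(OC)c(OC)c(OC)c2)c(OC)c1 | intermediate
20 | 2-bromo-3,4,5-trimethoxybenzaldehyde | O=Cc1cc(OC)c(OC)c(OC)c1Br | starting material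
21 | 2-[3,5-dimethoxy-4-(3,4,5-trimethoxyphenoxy)phenoxy]-3,4,5-trimethoxybenzaldehyde | O=Cc1cc(OC)c(OC)c(OC)c1Oc1cc(OC)c(Oc2cc(OC)c(OC)c(OC)c2)c(OC)c1 | intermediate
22 | 2-[3,5-dimethoxy-4-(3,4,5-trimethoxyphenoxy)phenoxy]-3,4,5-trimethoxyphenyl formate (not isolated) | O=COc1cc(OC)c(OC)c(OC)c1Oc1cc(OC)c(Oc2cc(OC)c(OC)c(OC)c2)c(OC)c1 | intermediate
23 | 2-[3,5-dimethoxy-4-(3,4,5-trimethoxyphenoxy)phenoxy]-3,4,5-trimethoxyphenol (per-O-methyl EFG phenol) | Oc1cc(OC)c(OC)c(OC)c1Oc1cc(OC)c(Oc2cc(OC)c(OC)c(OC)c2)c(OC)c1 | intermediate
24 | rac-methyl glycidyl ether, 2-(methoxymethyl)oxirane | COCC1CO1 | starting material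
25 | rac-1-{2-[3,5-dimethoxy-4-(3,4,5-trimethoxyphenoxy)phenoxy]-3,4,5-trimethoxyphenoxy}-3-methoxypropan-2-ol | COCC(O)COc1cc(OC)c(OC)c(OC)c1Oc1cc(OC)c(Oc2cc(OC)c(OC)c(OC)c2)c(OC)c1 | intermediate
26 | 1-{2-[3,5-dimethoxy-4-(3,4,5-trimethoxyphenoxy)phenoxy]-3,4,5-trimethoxyphenoxy}-3-methoxypropan-2-one | COCC(=O)COc1cc(OC)c(OC)c(OC)c1Oc1cc(OC)c(Oc2cc(OC)c(OC)c(OC)c2)c(OC)c1 | intermediate
27 | open-chain aminodienone from 14 and 26 (not isolated; double-bond geometry labile, not defined) | COCC(=O)C(Oc1cc(OC)c(OC)c(OC)c1Oc1cc(OC)c(Oc2cc(OC)c(OC)c(OC)c2)c(OC)c1)=CC(Oc1c(OC)c(OC)c(OC)cc1Oc1c(OC)cc(Oc2c(OC)cc(OC)cc2OC)cc1OC)=CN(C)C | intermediate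
28 | cyclised amine adduct, 5-(dimethylamino)-6-methoxycyclohexa-1,3-dien-1-ol with the EFG aryloxy group at C2 and the ABC aryloxy group at C4 (not isolated; present as its potassium dienolate; racemic, relative configuration immaterial) | COC1C(N(C)C)C(Oc2c(OC)c(OC)c(OC)cc2Oc2c(OC)cc(Oc3c(OC)cc(OC)cc3OC)cc2OC)=CC(Oc2cc(OC)c(OC)c(OC)c2Oc2cc(OC)c(Oc3cc(OC)c(OC)c(OC)c3)c(OC)c2)=C1O | intermediate
29 | heptadeca-O-methyl heptamer D4-phenol, 2-{2-[3,5-dimethoxy-4-(3,4,5-trimethoxyphenoxy)phenoxy]-3,4,5-trimethoxyphenoxy}-4-{6-[2,6-dimethoxy-4-(2,4,6-trimethoxyphenoxy)phenoxy]-2,3,4-trimethoxyphenoxy}-6-methoxyphenol | COc1cc(OC)c(Oc2cc(OC)c(Oc3cc(OC)c(OC)c(OC)c3Oc3cc(OC)c(O)c(Oc4cc(OC)c(OC)c(OC)c4Oc4cc(OC)c(Oc5cc(OC)c(OC)c(OC)c5)c(OC)c4)c3)c(OC)c2)c(OC)c1 | intermediate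
30 | CNP0130704.0, heptameric octadecaphenol | Oc1cc(O)c(Oc2cc(O)c(Oc3cc(O)c(O)c(O)c3Oc3cc(O)c(O)c(Oc4cc(O)c(O)c(O)c4Oc4cc(O)c(Oc5cc(O)c(O)c(O)c5)c(O)c4)c3)c(O)c2)c(O)c1 | target

## Step count and least certain steps

Total step count: 16. Longest linear sequence: 9 steps (steps 1, 2, 4, 5, 6, 7, 8, 15 and 16). The second branch (steps 9 to 14) has 6 steps before the convergence.

Step 15 (key step). The enolate of 26 may be used up by self-aldol condensation faster than it attacks the weakly electrophilic, vinylogous formamide carbonyl of 14. The sequence may also stall at the open-chain stage before the second deprotonation and ring closure. The fallback sets out from 14 and turns the neutral three-carbon unit into a cationic one. Heating 14 with dimethylammonium tetrafluoroborate in ethanol should give the 2-aryloxy-1,3-bis(dimethylamino)trimethinium tetrafluoroborate F1. The first C–C bond then forms by enolate attack on an iminium carbon, the established mode of vinamidinium benzannulations. Condensation of F1 with 26 and KOtBu in THF, with loss of two molecules of dimethylamine, comes back to the route at 29.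

Step 16. Ether cleavage may stop short of completion, because partly cleaved material can leave the solution as insoluble boron aggregates before all seventeen methoxy groups have reacted. The free polyphenol may also be lost to air oxidation during isolation. The fallback sets out from 29 and changes the isolation to a derivatise, purify and release sequence. The crude product of the BBr3 treatment is acetylated at once (Ac2O, pyridine) to the octadecaacetate F2, which is stable to air and can be chromatographed on silica, so that incompletely cleaved congeners can be removed. Acid-catalysed methanolysis of F2 (HCl, degassed MeOH, 40 °C, argon) then comes back to the route at 30.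

Step 9. Oxidative addition at the C–Br bond of 16 between two methoxy groups may be slow. Hydrodebromination of 16 and oxidative decay of the phenoxide of 15 could then take over at the temperature required. The fallback sets out from 15 and replaces copper catalysis by addition–elimination. The phenoxide of 15 reacts with catalogue 4-fluoro-3,5-dimethoxybenzaldehyde (Cs2CO3, DMSO, 120 °C), where the para formyl group stabilises the anionic adduct and fluoride is the leaving group. It comes back to the route at 17 and makes no new compound.

Step 6. Substitution at the β,β-diethoxyethyl bromide 11 by the doubly flanked phenoxide of 10 may be slow. Base-induced elimination of HBr from 11 could compete at the temperature needed. The fallback sets out from 10 and uses a much more reactive electrophile followed by oxidative cleavage. Allyl bromide and K2CO3 in DMF should give the allyl ether F3. Lemieux–Johnson cleavage (OsO4 cat., NaIO4, 2,6-lutidine, dioxane/water) should then give the aldehyde directly. This comes back to the route at 13 and bypasses 12 and step 7.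

## Further compounds

F1 | step 15 | 2-{6-[2,6-dimethoxy-4-(2,4,6-trimethoxyphenoxy)phenoxy]-2,3,4-trimethoxyphenoxy}-1,3-bis(dimethylamino)trimethinium tetrafluoroborate | C[N+](C)=C/C(Oc1c(OC)c(OC)c(OC)cc1Oc1c(OC)cc(Oc2c(OC)cc(OC)cc2OC)cc1OC)=C/N(C)C.F[B-](F)(F)F
F2 | step 16 | octadecaacetate of 30 | CC(=O)Oc1cc(OC(C)=O)c(Oc2cc(OC(C)=O)c(Oc3cc(OC(C)=O)c(OC(C)=O)c(OC(C)=O)c3Oc3cc(OC(C)=O)c(OC(C)=O)c(Oc4cc(OC(C)=O)c(OC(C)=O)c(OC(C)=O)c4Oc4cc(OC(C)=O)c(Oc5cc(OC(C)=O)c(OC(C)=O)c(OC(C)=O)c5)c(OC(C)=O)c4)c3)c(OC(C)=O)c2)c(OC(C)=O)c1
F0 | step 9 | none | none
F3 | step 6 | allyl ether of 10, 1-(allyloxy)-6-[2,6-dimethoxy-4-(2,4,6-trimethoxyphenoxy)phenoxy]-2,3,4-trimethoxybenzene | C=CCOc1c(OC)c(OC)c(OC)cc1Oc1c(OC)cc(Oc2c(OC)cc(OC)cc2OC)cc1OC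
A1 | alternative 1 | 2,4,6-trifluorobenzaldehyde | O=Cc1c(F)cc(F)cc1F
A2 | alternative 1 | heptamer with ring D as 2-fluoro-4,6-bis(aryloxy)benzaldehyde | COc1cc(OC)c(Oc2cc(OC)c(Oc3cc(OC)c(OC)c(OC)c3Oc3cc(F)c(C=O)c(Oc4cc(OC)c(OC)c(OC)c4Oc4cc(OC)c(Oc5cc(OC)c(OC)c(OC)c5)c(OC)c4)c3)c(OC)c2)c(OC)c1
A3 | alternative 1 | heptamer with ring D as 2-methoxy-4,6-bis(aryloxy)benzaldehyde | COc1cc(OC)c(Oc2cc(OC)c(Oc3cc(OC)c(OC)c(OC)c3Oc3cc(OC)c(C=O)c(Oc4cc(OC)c(OC)c(OC)c4Oc4cc(OC)c(Oc5cc(OC)c(OC)c(OC)c5)c(OC)c4)c3)c(OC)c2)c(OC)c1
A4 | alternative 2 | dimethyl squarate, 3,4-dimethoxycyclobut-3-ene-1,2-dione | COC1=C(OC)C(=O)C1=O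
A5 | alternative 2 | rac-2-[3,5-dimethoxy-4-(3,4,5-trimethoxyphenoxy)phenoxy]-3,4-dimethoxy-4-(1-methoxyvinyl)cyclobut-2-en-1-one | O=C1C(Oc2cc(OC)c(Oc3cc(OC)c(OC)c(OC)c3)c(OC)c2)=C(OC)C1(OC)C(=C)OC
A6 | alternative 2 | per-O-methyl EFG phenol with free E1 hydroxyl (identical with 23) | Oc1cc(OC)c(OC)c(OC)c1Oc1cc(OC)c(Oc2cc(OC)c(OC)c(OC)c2)c(OC)c1
A7 | alternative 3 | per-O-methyl hexamer phenol of rings B to G with free B1 hydroxyl | Oc1cc(OC)c(Oc2cc(OC)c(OC)c(OC)c2Oc2cc(OC)c(OC)c(Oc3cc(OC)c(OC)c(OC)c3Oc3cc(OC)c(Oc4cc(OC)c(OC)c(OC)c4)c(OC)c3)c2)c(OC)c1
A8 | alternative 3 | S-tert-butyl 6-aryloxy-3,5-dioxohexanethioate on the B1 oxygen of A7 | CC(C)(C)SC(=O)CC(=O)CC(=O)COc1cc(OC)c(Oc2cc(OC)c(OC)c(OC)c2Oc2cc(OC)c(OC)c(Oc3cc(OC)c(OC)c(OC)c3Oc3cc(OC)c(Oc4cc(OC)c(OC)c(OC)c4)c(OC)c3)c2)c(OC)c1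
A9 | alternative 3 | heptamer with free phloroglucinol ring A and fifteen methyl ethers | Oc1cc(O)c(Oc2cc(OC)c(Oc3cc(OC)c(OC)c(OC)c3Oc3cc(OC)c(OC)c(Oc4cc(OC)c(OC)c(OC)c4Oc4cc(OC)c(Oc5cc(OC)c(OC)c(OC)c5)c(OC)c4)c3)c(OC)c2)c(O)c1
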